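**Retrosynthetic overview**

- Numbering: carbocycle C1–C10; oxirane C1–O–C10; C14 methyl on C10; C3 ketone; C15H2OH on C4; γ-lactone C6–O–C12 with C11(=C13) on C7; ester on C8. The strategy rests on C8–OH being homoallylic to the Z-trisubstituted C1=C10 olefin (later the oxirane) inside the ten-membered ring: the retron of a 2-methylallylboration with boron on C1 and C9 adding to a C8 aldehyde.
- Disconnections: target ⇒ C8–OH-directed epoxidation, C8 acylation, dithiane hydrolysis and lactone methylenation ⇒ macrocycle 22 ⇒ C8–C9 allylboration of lactone aldehyde 20 ⇒ copper-catalysed SN2′ borylation of an allylic carbonate (C1–B).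
- Precursor assembly: Evans syn-aldol/lactonisation (C6–C7), Corey–Seebach alkylation of a C3 dithiane (C2–C3), organocatalytic α-hydroxymethylation (C4).
- Ring order: γ-lactone (step 9), ten-membered carbocycle (step 15), oxirane (step 18).

Key step: step 15

Assumption: QuinoxP* is taken to deliver boron to one C1 face of the β-methyl allylic carbonate; whichever ligand antipode gives the 1R boronate is the one used.

**Route**

Step 1
Reactants: 1 2-methyl-2-vinyloxirane
Product: 2 (2E)-4-chloro-2-methylbut-2-en-1-ol
Conditions: TiCl4 (1.2 equiv), CH2Cl2, −85 °C; 1 M HCl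
Reagents that add atoms: titanium tetrachloride, Cl[Ti](Cl)(Cl)Cl
Why: Lewis-acid SN2′ opening of a vinyl oxirane, in which chloride attacks the vinyl terminus of the TiCl4-bound epoxide and the s-trans conformer should give the E-trisubstituted olefin carrying C9 (CH2OH), C10 (with C14), C1 and C2 (CH2Cl).

Step 2
Reactants: 2 (2E)-4-chloro-2-methylbut-2-en-1-ol
Product: 3 (2E)-(4-chloro-2-methylbut-2-en-1-yloxy)triethylsilane
Conditions: Et3SiCl, imidazole, CH2Cl2, 0 °C
Reagents that add atoms: chlorotriethylsilane, CC[Si](CC)(CC)Cl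
Why: Standard silylation of a primary alcohol, giving a triethylsilyl ether that can later be cleaved in the presence of the primary TBS ether.

Step 3
Reactants: 4 4-oxobutyl acetate
Product: 6 (3S)-3-(1,3-dithian-2-yl)-4-hydroxybutyl acetate, via hydroxy aldehyde 5 (not isolated)
Conditions: (R)-α,α-diphenylprolinol trimethylsilyl ether (10 mol %), 37% aq. HCHO, pH 7 phosphate buffer, toluene, 23 °C; then HS(CH2)3SH, BF3·OEt2 (0.3 equiv), CH2Cl2, −20 °C
Reagents that add atoms: formaldehyde, C=O; propane-1,3-dithiol, SCCCS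
Why: Enamine-catalysed α-hydroxymethylation (organocatalytic cross-aldol with formaldehyde), in which formaldehyde attacks the E-enamine on the face away from the diphenyl(silyloxy)methyl group of the R-catalyst to set C4 as S, followed by immediate Lewis-acid thioacetalisation of the labile β-hydroxy aldehyde.

Step 4
Reactants: 6 (3S)-3-(1,3-dithian-2-yl)-4-hydroxybutyl acetate
Product: 7 (3S)-4-(tert-butyldimethylsilyloxy)-3-(1,3-dithian-2-yl)butyl acetate
Conditions: t-BuMe2SiCl, imidazole, DMF, 23 °C
Reagents that add atoms: tert-butyldimethylsilyl chloride, CC(C)(C)[Si](C)(C)Cl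
Why: Standard silylation of the primary C15 hydroxyl.

Step 5
Reactants: 7 (3S)-4-(tert-butyldimethylsilyloxy)-3-(1,3-dithian-2-yl)butyl acetate
Product: 8 (3S)-4-(tert-butyldimethylsilyloxy)-3-(1,3-dithian-2-yl)butan-1-ol
Conditions: K2CO3 (0.2 equiv), MeOH, 23 °C
Reagents that add atoms: none
Why: Base-catalysed methanolysis of the acetate, to which the silyl ether and the dithiane are inert.

Step 6
Reactants: 8 (3S)-4-(tert-butyldimethylsilyloxy)-3-(1,3-dithian-2-yl)butan-1-ol; 3 (2E)-(4-chloro-2-methylbut-2-en-1-yloxy)triethylsilane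
Product: 9 (3S)-4-(tert-butyldimethylsilyloxy)-3-{2-[(2E)-3-methyl-4-(triethylsilyloxy)but-2-en-1-yl]-1,3-dithian-2-yl}butan-1-ol
Conditions: t-BuLi (2.2 equiv), THF/HMPA 10:1, −78 °C; then 3, −78 → −40 °C
Reagents that add atoms: none
Why: Corey–Seebach alkylation, in which the first equivalent of t-BuLi forms the lithium alkoxide and the second the 2-lithio-1,3-dithiane, which is alkylated at carbon by the primary allylic chloride in SN2 fashion with retention of the E olefin (forms C2–C3).

Step 7
Reactants: 9 the C6 alcohol from step 6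
Product: 10 (3S)-4-(tert-butyldimethylsilyloxy)-3-{2-[(2E)-3-methyl-4-(triethylsilyloxy)but-2-en-1-yl]-1,3-dithian-2-yl}butanal
Conditions: SO3·pyridine, DMSO, i-Pr2NEt, CH2Cl2, 0 °C
Reagents that add atoms: none
Why: Parikh–Doering oxidation, an activated-DMSO method that leaves the dithiane sulfur, both silyl ethers and the olefin untouched and gives an aldehyde with no α-stereocentre.

Step 8
Reactants: 11 (S)-4-benzyl-oxazolidin-2-one; 12 methyl 4-chloro-4-oxobutanoate
Product: 13 methyl 4-[(4S)-4-benzyl-2-oxo-oxazolidin-3-yl]-4-oxobutanoate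
Conditions: n-BuLi, THF, −78 °C; then 12, −78 → 0 °C
Reagents that add atoms: none
Why: N-acylation of the lithiated oxazolidinone by the acid chloride.

Step 9
Reactants: 10 the C6 aldehyde from step 7; 13 methyl 4-[(4S)-4-benzyl-2-oxo-oxazolidin-3-yl]-4-oxobutanoate
Product: 15 trans-γ-lactone imide (4S,6R,7S) with the C6–O–C12 lactone closed; C7 carries the C8 acyl oxazolidinone; C3 dithiane; C15 OTBS; C9 OSiEt3, via syn-aldol adduct 14 (not isolated)
Conditions: 13 (1.3 equiv), Bu2BOTf, i-Pr2NEt, CH2Cl2, 0 °C; 10, −78 → 0 °C; pH 7 buffer, MeOH; then PPTS (cat.), CH2Cl2, 23 °C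
Reagents that add atoms: none
Why: Evans syn-aldol followed by lactonisation, in which the Z-boron enolate formed α to the imide (not α to the ester) adds to 10 through a Zimmerman–Traxler chair on the face away from the benzyl group to set C7 and C6 (6R), and the C6 hydroxyl then closes onto the methyl ester to give the trans-4,5-disubstituted γ-lactone.

Step 10
Reactants: 15 trans-γ-lactone imide (C9 OSiEt3)
Product: 16 trans-γ-lactone imide with free C9 allylic alcohol (4S,6R,7S)
Conditions: PPTS (0.2 equiv), MeOH/CH2Cl2 1:1, 0 °C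
Reagents that add atoms: none
Why: Acid-catalysed methanolysis of the primary allylic triethylsilyl ether, which is far more labile than the primary TBS ether.

Step 11
Reactants: 16 trans-γ-lactone imide with free C9 allylic alcohol
Product: 17 trans-γ-lactone imide C9 methyl carbonate (4S,6R,7S)
Conditions: ClCO2Me, pyridine, CH2Cl2, 0 °C
Reagents that add atoms: methyl chloroformate, COC(=O)Cl
Why: Standard carbonate formation on the primary allylic alcohol, installing the leaving group for the borylation.

Step 12
Reactants: 17 trans-γ-lactone imide C9 methyl carbonate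
Product: 18 hydroxymethyl lactone allylic carbonate (4S,6R,7R) with C8H2OH on C7
Conditions: NaBH4, THF/H2O 3:1, 0 °C
Reagents that add atoms: none
Why: Chemoselective borohydride reduction of the activated exocyclic imide carbonyl to the primary alcohol with release of the auxiliary, the γ-lactone and the carbonate reacting much more slowly at 0 °C and acyl transfer to O8 being blocked because it would pass through a strained 2,5-dioxabicyclo[2.2.1]heptane.

Step 13
Reactants: 18 hydroxymethyl lactone allylic carbonate
Product: 19 hydroxymethyl lactone with C1 allylic pinacolboronate (1R,4S,6R,7R) and C10(CH3)=C9H2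
Conditions: CuCl (5 mol %), QuinoxP* (5.5 mol %, the single enantiomer that furnishes 19), KOt-Bu (10 mol %), B2pin2 (1.5 equiv), THF, 0 °C
Reagents that add atoms: bis(pinacolato)diboron, CC1(C)OB(OC1(C)C)B1OC(C)(C)C(C)(C)O1
Why: Copper-catalysed γ-selective (SN2′) boryl substitution of a primary allylic carbonate, in which the boryl copper species adds across C1=C10 with boron on C1 and the carbonate is expelled from C9 to leave the 1,1-disubstituted olefin, the C2-symmetric bisphosphine choosing the C1 face.

Step 14
Reactants: 19 hydroxymethyl lactone with C1 allylic pinacolboronate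
Product: 20 lactone aldehyde with C1 allylic boronate (1R,4S,6R,7S)
Conditions: Dess–Martin periodinane (1.3 equiv), NaHCO3, CH2Cl2, 0 °C, 30 min; used at once
Reagents that add atoms: none
Why: Dess–Martin oxidation under buffered, non-basic conditions, which should spare the C–B bond and the dithiane over a short reaction time and leave the trans C7 centre unepimerised.

Step 15
Reactants: 20 lactone aldehyde with C1 allylic boronate
Product: 22 ten-membered Z-homoallylic alcohol lactone (1(10)Z,4S,6R,7R,8R), via cyclised pinacol borate 21 (not isolated)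
Conditions: toluene (0.003 M), 4 Å molecular sieves, 70 °C; then MeOH, aq. NaHCO3, 23 °C
Reagents that add atoms: none
Why: Proposed new method: boron of the C1 pinacolboronate binds the C8 aldehyde oxygen, and B, C1, C10, C9, C8 and O pass through a six-membered chair in which C8–C9 forms while B–C1 breaks and the double bond moves to C1=C10 (allyl transposition). The closest known reactions are intermolecular additions of α-substituted allyl pinacolboronates to aldehydes, which are Z-selective with chirality transfer, and intramolecular allylborations that close five- to seven-membered rings; here the same chair has to close a ten-membered ring. The carbocycle C1–C10 closes by attack of C9 on the formyl carbon, exo at the carbonyl and with the olefin transposed into the ring, the C2–C7 chain bridging the axial position on C1 and the equatorial position on C8. C8 is the only new stereocentre and is set by the C1–B centre: with C2 axial (clear of the pinacol oxygens and of the C14 methyl on C10) and C7 equatorial, the 1R boronate should give 8R and the Z olefin from one chair. The step needs ring closure to beat intermolecular addition, the aldehyde to react and not the lactone, and C7 to stay unepimerised; high dilution, the inertness of pinacol allylboronates toward esters and the absence of acid, base or metal are meant to secure these.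

Step 16
Reactants: 22 ten-membered Z-homoallylic alcohol lactone
Product: 25 α-methylene lactone alcohol (1(10)Z,4S,6R,7R,8R) with C11=C13H2, via Mannich base 23 (not isolated), via trimethylammonium iodide 24 (not isolated)
Conditions: LiN(i-Pr)2 (2.4 equiv), THF, −78 °C; [Me2N=CH2]I (4 equiv), −78 → −20 °C; AcOH; then MeI, CH2Cl2/MeOH, 23 °C; then aq. NaHCO3, CH2Cl2
Reagents that add atoms: N,N-dimethylmethyleneiminium iodide, C[N+](C)=C.[I-]
Why: Eschenmoser methylenation, in which LiN(i-Pr)2 removes O8–H and one C11–H (the dithiane keeps C3 non-enolisable), the lactone enolate undergoes a Mannich reaction with the iminium salt, and quaternisation followed by base elimination forms C11=C13, acyl transfer to the O8 alkoxide again being blocked by the bicyclo[2.2.1] intermediate it would require.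

Step 17
Reactants: 25 α-methylene lactone alcohol
Product: 26 C3 ketone (1(10)Z,4S,6R,7R,8R) with free C8–OH and C15 OTBS
Conditions: PhI(OCOCF3)2 (1.5 equiv), NaHCO3, MeCN/H2O 9:1, 0 °C, 15 min
Reagents that add atoms: water, O
Why: Hypervalent-iodine-mediated oxidative hydrolysis of the dithiane, in which sulfur is oxidised far faster than the trisubstituted olefin, the sulfur fragment leaves as the disulfide so that no thiol can add to the methylene lactone, and the buffered medium should leave the β,γ-unsaturated ketone unconjugated.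

Step 18
Reactants: 26 C3 ketone
Product: 27 epoxy alcohol (1R,4S,6R,7R,8R,10S)
Conditions: VO(acac)2 (10 mol %), t-BuOOH (decane, 1.5 equiv), CH2Cl2, 0 → 23 °C
Reagents that add atoms: tert-butyl hydroperoxide, CC(C)(C)OO
Why: Vanadium-catalysed hydroxyl-directed epoxidation of a homoallylic alcohol, in which the vanadate ester of O8 delivers the peroxide oxygen through the chair O8–C8–C9–C10=C1 with C7 equatorial (the chair that closed the ring in step 15), so that oxygen should enter on the olefin face from which boron left and give the 1R,10S oxirane while the electron-poor methylene lactone stays inert.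

Step 19
Reactants: 27 epoxy alcohol; 28 (R)-2-methylbutanoic acid
Product: 29 C15 tert-butyldimethylsilyl ether of the target (1R,4S,6R,7S,8R,10S; 2R in the ester)
Conditions: DCC, DMAP (10 mol %), CH2Cl2, 0 °C
Reagents that add atoms: none
Why: Steglich esterification of the secondary C8 alcohol under nearly neutral conditions with only catalytic DMAP at 0 °C, chosen to spare the β,γ-epoxy ketone and the α-stereocentre of the acid.

Step 20
Reactants: 29 C15 tert-butyldimethylsilyl ether of the target
Product: 30 CNP0219035.1 (1R,4S,6R,7S,8R,10S; (2R)-2-methylbutanoate)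
Conditions: Et3N·3HF, MeCN, 0 → 23 °C
Reagents that add atoms: none
Why: Fluoride desilylation of a primary TBS ether with a nearly neutral HF source, chosen so that the oxirane, the β-hydroxy ketone being released and the methylene lactone should survive.

**Compound list**

1 | 2-methyl-2-vinyloxirane (racemic) | C=CC1(C)CO1 | starting material
2 | (2E)-4-chloro-2-methylbut-2-en-1-ol | OC/C(C)=C/CCl | intermediate
3 | (2E)-(4-chloro-2-methylbut-2-en-1-yloxy)triethylsilane | CC[Si](CC)(CC)OC/C(C)=C/CCl | intermediate
4 | 4-oxobutyl acetate | CC(=O)OCCCC=O | starting material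
5 | (3S)-3-formyl-4-hydroxybutyl acetate | CC(=O)OCC[C@@H](CO)C=O | intermediate
6 | (3S)-3-(1,3-dithian-2-yl)-4-hydroxybutyl acetate | CC(=O)OCC[C@@H](CO)C1SCCCS1 | intermediate
7 | (3S)-4-(tert-butyldimethylsilyloxy)-3-(1,3-dithian-2-yl)butyl acetate | CC(=O)OCC[C@@H](CO[Si](C)(C)C(C)(C)C)C1SCCCS1 | intermediate
8 | (3S)-4-(tert-butyldimethylsilyloxy)-3-(1,3-dithian-2-yl)butan-1-ol | OCC[C@@H](CO[Si](C)(C)C(C)(C)C)C1SCCCS1 | intermediate
9 | (3S)-4-(tert-butyldimethylsilyloxy)-3-{2-[(2E)-3-methyl-4-(triethylsilyloxy)but-2-en-1-yl]-1,3-dithian-2-yl}butan-1-ol | OCC[C@@H](CO[Si](C)(C)C(C)(C)C)C1(SCCCS1)C/C=C(C)/CO[Si](CC)(CC)CC | intermediate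
10 | (3S)-4-(tert-butyldimethylsilyloxy)-3-{2-[(2E)-3-methyl-4-(triethylsilyloxy)but-2-en-1-yl]-1,3-dithian-2-yl}butanal | O=CC[C@@H](CO[Si](C)(C)C(C)(C)C)C1(SCCCS1)C/C=C(C)/CO[Si](CC)(CC)CC | intermediate
11 | (S)-4-benzyl-oxazolidin-2-one | O=C1N[C@@H](Cc2ccccc2)CO1 | starting material
12 | methyl 4-chloro-4-oxobutanoate | COC(=O)CCC(=O)Cl | starting material
13 | methyl 4-[(4S)-4-benzyl-2-oxo-oxazolidin-3-yl]-4-oxobutanoate | COC(=O)CCC(=O)N1[C@@H](Cc2ccccc2)COC1=O | intermediate
14 | syn-aldol adduct (4S,6R,7S): methyl ester with C6–OH and the C8 acyl oxazolidinone on C7 | COC(=O)C[C@H](C(=O)N1[C@@H](Cc2ccccc2)COC1=O)[C@H](O)C[C@@H](CO[Si](C)(C)C(C)(C)C)C1(SCCCS1)C/C=C(C)/CO[Si](CC)(CC)CC | intermediate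
15 | trans-γ-lactone imide (4S,6R,7S), C9 OSiEt3 | O=C(N1[C@@H](Cc2ccccc2)COC1=O)[C@H]1CC(=O)O[C@@H]1C[C@@H](CO[Si](C)(C)C(C)(C)C)C1(SCCCS1)C/C=C(C)/CO[Si](CC)(CC)CC | intermediate
16 | trans-γ-lactone imide (4S,6R,7S), C9 OH | O=C(N1[C@@H](Cc2ccccc2)COC1=O)[C@H]1CC(=O)O[C@@H]1C[C@@H](CO[Si](C)(C)C(C)(C)C)C1(SCCCS1)C/C=C(C)/CO | intermediate
17 | trans-γ-lactone imide (4S,6R,7S), C9 methyl carbonate | O=C(N1[C@@H](Cc2ccccc2)COC1=O)[C@H]1CC(=O)O[C@@H]1C[C@@H](CO[Si](C)(C)C(C)(C)C)C1(SCCCS1)C/C=C(C)/COC(=O)OC | intermediate
18 | hydroxymethyl lactone allylic carbonate (4S,6R,7R) | OC[C@H]1CC(=O)O[C@@H]1C[C@@H](CO[Si](C)(C)C(C)(C)C)C1(SCCCS1)C/C=C(C)/COC(=O)OC | intermediate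
19 | hydroxymethyl lactone with C1 allylic pinacolboronate (1R,4S,6R,7R) | OC[C@H]1CC(=O)O[C@@H]1C[C@@H](CO[Si](C)(C)C(C)(C)C)C1(SCCCS1)C[C@@H](B2OC(C)(C)C(C)(C)O2)C(C)=C | intermediate
20 | lactone aldehyde with C1 allylic boronate (1R,4S,6R,7S) | O=C[C@H]1CC(=O)O[C@@H]1C[C@@H](CO[Si](C)(C)C(C)(C)C)C2(SCCCS2)C[C@@H](B3OC(C)(C)C(C)(C)O3)C(C)=C | intermediate
21 | cyclised pinacol borate ester of 22 (O8–Bpin) | C1C(=O)O[C@@H]2C[C@@H](CO[Si](C)(C)C(C)(C)C)C3(SCCCS3)C/C=C(C)\C[C@@H](OB4OC(C)(C)C(C)(C)O4)[C@@H]12 | intermediate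
22 | ten-membered Z-homoallylic alcohol lactone (1(10)Z,4S,6R,7R,8R) | C1C(=O)O[C@@H]2C[C@@H](CO[Si](C)(C)C(C)(C)C)C3(SCCCS3)C/C=C(C)\C[C@@H](O)[C@@H]12 | intermediate
23 | Mannich base: 11-(dimethylaminomethyl) lactone, C11 epimers | CN(C)CC1C(=O)O[C@@H]2C[C@@H](CO[Si](C)(C)C(C)(C)C)C3(SCCCS3)C/C=C(C)\C[C@@H](O)[C@@H]12 | intermediate
24 | trimethylammonium iodide of 23 | C[N+](C)(C)CC1C(=O)O[C@@H]2C[C@@H](CO[Si](C)(C)C(C)(C)C)C3(SCCCS3)C/C=C(C)\C[C@@H](O)[C@@H]12.[I-] | intermediate
25 | α-methylene lactone alcohol (1(10)Z,4S,6R,7R,8R), C3 dithiane | C=C1C(=O)O[C@@H]2C[C@@H](CO[Si](C)(C)C(C)(C)C)C3(SCCCS3)C/C=C(C)\C[C@@H](O)[C@@H]12 | intermediate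
26 | C3 ketone (1(10)Z,4S,6R,7R,8R), C8 OH, C15 OTBS | C=C1C(=O)O[C@@H]2C[C@@H](CO[Si](C)(C)C(C)(C)C)C(=O)C/C=C(C)\C[C@@H](O)[C@@H]12 | intermediate
27 | epoxy alcohol (1R,4S,6R,7R,8R,10S) | C=C1C(=O)O[C@@H]2C[C@@H](CO[Si](C)(C)C(C)(C)C)C(=O)C[C@H]3O[C@@]3(C)C[C@@H](O)[C@@H]12 | intermediate
28 | (R)-2-methylbutanoic acid | CC[C@@H](C)C(=O)O | starting material
29 | C15 tert-butyldimethylsilyl ether of the target (1R,4S,6R,7S,8R,10S) | C=C1C(=O)O[C@@H]2C[C@@H](CO[Si](C)(C)C(C)(C)C)C(=O)C[C@H]3O[C@@]3(C)C[C@@H](OC(=O)[C@H](C)CC)[C@@H]12 | intermediate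
30 | CNP0219035.1 (1R,4S,6R,7S,8R,10S; (2R)-2-methylbutanoate) | C=C1C(=O)O[C@@H]2C[C@@H](CO)C(=O)C[C@H]3O[C@@]3(C)C[C@@H](OC(=O)[C@H](C)CC)[C@@H]12 | target

**Step count and risk**

Total step count: 20. Longest linear sequence: 17 steps (steps 3–7 and 9–20, from 4).

Steps most likely to fail:

1. Step 15 (key step). What may go wrong: intermolecular allylboration (oligomerisation) may outrun ring closure, or ring strain may force closure through a boat or through the chair with C2 equatorial, giving the E olefin or the C8 epimer. Fallback (known chemistry, ring closure at C1=C10 by olefin metathesis), setting out from 8 and returning at 22: 8 is alkylated as in step 6 but with allyl bromide to give allyl dithiane alcohol F1, which is oxidised (SO3·pyridine, DMSO, i-Pr2NEt) to aldehyde F2. The Evans aldol with 13 as in step 9 gives aldol adduct F3 and, after lactonisation, lactone imide F4. NaBH4 in THF/H2O gives hydroxymethyl lactone F5, and Dess–Martin oxidation gives formyl lactone F6. The antipode of B-methallyldiisopinocampheylborane that attacks the aldehyde face leading to 8R (Et2O, −78 °C, ethanolamine work-up) gives, under reagent control, homoallylic alcohol F7. The second-generation Grubbs catalyst in dilute toluene at 80 °C then joins the allyl and 2-methylallyl olefins with loss of ethene, the ten-membered ring enforcing the Z geometry, to give 22.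

2. Step 13. What may go wrong: slow boryl copper addition across the β-methyl-substituted olefin, or poor facial selectivity at C1. Fallback, setting out from 18 and returning at 19: stereocontrol is moved from the catalyst to a separation. Compound 18 is borylated with CuCl, Xantphos, KOt-Bu and B2pin2 (a ligand without chirality, the system for which γ-selective boryl substitution of allylic carbonates is best established), giving 19 together with its C1 epimer F8. The two are diastereomers and are separated by chromatography, and 19 goes on to step 14.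

3. Step 18. What may go wrong: oxygen delivery through the alternative chair (poor facial selectivity), or isomerisation of the β,γ-unsaturated ketone under the vanadium conditions. Fallback, setting out from 26 and returning at 27: facial control is moved from the substrate hydroxyl to the reagent by a Shi epoxidation. The enantiomer of the fructose-derived ketone whose spiro transition state places the dioxirane on the C8-bearing olefin face is used with KHSO5 in a NaHCO3-buffered MeCN/water mixture at 0 °C. This makes no new compound (F0).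

Further compounds
F1 | step 15 | (3S)-3-(2-allyl-1,3-dithian-2-yl)-4-(tert-butyldimethylsilyloxy)butan-1-ol | OCC[C@@H](CO[Si](C)(C)C(C)(C)C)C1(SCCCS1)CC=C
F2 | step 15 | (3S)-3-(2-allyl-1,3-dithian-2-yl)-4-(tert-butyldimethylsilyloxy)butanal | O=CC[C@@H](CO[Si](C)(C)C(C)(C)C)C1(SCCCS1)CC=C
F3 | step 15 | syn-aldol adduct of F2 and 13 (4S,6R,7S) | COC(=O)C[C@H](C(=O)N1[C@@H](Cc2ccccc2)COC1=O)[C@H](O)C[C@@H](CO[Si](C)(C)C(C)(C)C)C1(SCCCS1)CC=C
F4 | step 15 | trans-γ-lactone imide with 2-allyl dithiane (4S,6R,7S) | O=C(N1[C@@H](Cc2ccccc2)COC1=O)[C@H]1CC(=O)O[C@@H]1C[C@@H](CO[Si](C)(C)C(C)(C)C)C1(SCCCS1)CC=C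
F5 | step 15 | hydroxymethyl lactone with 2-allyl dithiane (4S,6R,7R) | OC[C@H]1CC(=O)O[C@@H]1C[C@@H](CO[Si](C)(C)C(C)(C)C)C1(SCCCS1)CC=C
F6 | step 15 | formyl lactone with 2-allyl dithiane (4S,6R,7S) | O=C[C@H]1CC(=O)O[C@@H]1C[C@@H](CO[Si](C)(C)C(C)(C)C)C1(SCCCS1)CC=C
F7 | step 15 | 8R homoallylic alcohol with 2-methylallyl on C8 and allyl on C3 (4S,6R,7R,8R) | C=C(C)C[C@@H](O)[C@H]1CC(=O)O[C@@H]1C[C@@H](CO[Si](C)(C)C(C)(C)C)C1(SCCCS1)CC=C
F8 | step 13 | C1 epimer of 19 (1S,4S,6R,7R) | OC[C@H]1CC(=O)O[C@@H]1C[C@@H](CO[Si](C)(C)C(C)(C)C)C1(SCCCS1)C[C@H](B2OC(C)(C)C(C)(C)O2)C(C)=C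
F0 | step 18 | none | none
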